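**Retrosynthetic overview**
1. Target 26 ⇐ acyl differentiation of the cis-1,2-diol 20 (cyclic orthoester opening puts acetate on O2, then isovalerate on O1) ⇐ 1,2-dione 19, reduced from the face opposite the angular CH2OSi group.
2. 19 ⇐ ring-A enone 17 (α'-hydroxylation, oxidation); the axial C8 hydroxyl comes from a bulky hydride, and the C6 isopropenyl group from axial conjugate addition to the ring-B enone 11.
3. trans-Decalin enone 10 ⇐ ring A closed by a SmI2 Reformatsky-type aldol/dehydration (C3–C4 bond) in the trans-disubstituted β-keto ester 8 ⇐ anti-alkylation of 6 with 1,3-dibromoacetone (quaternary C8a).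
4. 6 ⇐ new step: carbene-catalysed enantioselective Stetter addition of acetaldehyde to enone ester 4; this first stereocentre (later C4a) relays all the others.
5. Ring order: ring B is the cyclohexane of commercial 1, ring A is formed second (step 4). Bicyclic compounds use naphthalene locants: C8a quaternary fusion carbon, C4a fusion CH, C4 methyl-bearing alkene carbon, C6 isopropenyl carbon.

Assumption: the (5aR,10bS) precatalyst is taken to give the (2S) adduct 6; if the induction proves opposite, its commercially available mirror image is used.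

**Step 1**
Reactants: 1 methyl 2-oxocyclohexane-1-carboxylate
Product: 4 methyl 6-oxocyclohex-1-ene-1-carboxylate, via selenide 2 (not isolated), via selenoxide 3 (not isolated)
Conditions: PhSeCl, pyridine, CH2Cl2, 0 °C; then 30% aq H2O2, 0 °C to rt
Reagents that add atoms: benzeneselenenyl chloride Cl[Se]c1ccccc1 (phenylselanyl group, carried by 2 and 3 only); hydrogen peroxide OO (oxygen, carried by 3 only)
Why: α-Selenenylation of the β-keto ester, oxidation to the selenoxide and spontaneous syn-elimination (Reich–Sharpless selenoxide elimination) give the doubly activated cyclohexenone, which is used at once because it dimerises on standing; no stereocentre is formed.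

**Step 2**
Reactants: 4 methyl 6-oxocyclohex-1-ene-1-carboxylate; 5 acetaldehyde
Product: 6 methyl (2S)-2-acetyl-6-oxocyclohexane-1-carboxylate
Conditions: 5 (5 equiv), (5aR,10bS)-2-(pentafluorophenyl)-5a,10b-dihydro-4H,6H-indeno[2,1-b][1,2,4]triazolo[4,3-d][1,4]oxazin-2-ium tetrafluoroborate (15 mol %), i-Pr2NEt (20 mol %), tert-amyl alcohol, 0 °C
Reagents that add atoms: none
Why: Proposed new method: an enantioselective intermolecular Stetter reaction of acetaldehyde with a cyclic 2-alkoxycarbonyl enone, in which the chiral triazolylidene turns acetaldehyde into a nucleophilic Breslow intermediate (acetyl anion equivalent) that adds to the doubly activated C=C of 4 on the face left open by the indane wall of the catalyst, after which proton transfer to the β-keto ester enolate and loss of the carbene give the 1,4-diketone and set C2 as S (C1 is a labile keto/enol position fixed in step 3); the closest known reaction type is the carbene-catalysed asymmetric intermolecular Stetter addition of aldehydes to alkylidene malonates, alkylidene keto amides and nitroalkenes.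

**Step 3**
Reactants: 6 methyl (2S)-2-acetyl-6-oxocyclohexane-1-carboxylate; 7 1,3-dibromopropan-2-one
Product: 8 methyl (1S,2S)-2-acetyl-1-(3-bromo-2-oxopropyl)-6-oxocyclohexane-1-carboxylate
Conditions: 7 (3 equiv), K2CO3, acetone, 0 °C to rt
Reagents that add atoms: none
Why: SN2 C-alkylation of the potassium enolate of the β-keto ester (far more acidic than the acetyl group) takes place anti to the adjacent acetyl substituent, which allylic strain against the enolate ester holds pseudoaxial, so the quaternary centre is formed with the bromo-oxopropyl chain trans to acetyl (1S,2S), and the excess dihalide prevents double alkylation.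

**Step 4**
Reactants: 8 methyl (1S,2S)-2-acetyl-1-(3-bromo-2-oxopropyl)-6-oxocyclohexane-1-carboxylate
Product: 10 methyl (4aR,8aS)-4-methyl-2,8-dioxo-1,2,4a,5,6,7,8,8a-octahydronaphthalene-8a-carboxylate, via aldol adduct 9 (not isolated)
Conditions: SmI2 (2.2 equiv), THF, −78 °C; then p-toluenesulfonic acid monohydrate (10 mol %), CH2Cl2, rt
Reagents that add atoms: none
Why: SmI2 cleaves the C–Br bond to a regiodefined samarium enolate whose intramolecular Reformatsky-type aldol addition to the neighbouring acetyl ketone closes ring A through a six-membered chelated transition state (closure onto the neopentyl ring ketone would be a disfavoured 5-enolendo process), and acid-catalysed dehydration of the tertiary aldol gives the conjugated enone, the trans ring fusion (4aR,8aS) following from the trans relationship set in step 3.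

**Step 5**
Reactants: 10 methyl (4aR,8aS)-4-methyl-2,8-dioxo-1,2,4a,5,6,7,8,8a-octahydronaphthalene-8a-carboxylate
Product: 11 methyl (4aR,8aS)-4-methyl-2,8-dioxo-1,2,4a,5,8,8a-hexahydronaphthalene-8a-carboxylate
Conditions: 2-iodoxybenzoic acid (1.5 equiv), 4-methoxypyridine N-oxide (1.5 equiv), DMSO, rt
Reagents that add atoms: none
Why: Dehydrogenation of a ketone to the enone with 2-iodoxybenzoic acid (Nicolaou protocol, run at room temperature with the N-oxide ligand) can only desaturate C6–C7, because the other α-carbon of the C8 ketone is quaternary and the ring-A enone has no hydrogen on C8a; the stereocentres are untouched.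

**Step 6**
Reactants: 11 methyl (4aR,8aS)-4-methyl-2,8-dioxo-1,2,4a,5,8,8a-hexahydronaphthalene-8a-carboxylate; 12 isopropenylmagnesium bromide
Product: 13 methyl (4aR,6S,8aS)-4-methyl-2,8-dioxo-6-(prop-1-en-2-yl)-1,2,4a,5,6,7,8,8a-octahydronaphthalene-8a-carboxylate
Conditions: 12 (1.3 equiv, slow addition), CuBr·SMe2 (10 mol %), THF, −78 °C; aq NH4Cl
Reagents that add atoms: none
Why: Copper-catalysed conjugate addition of the Grignard reagent occurs only at the β-unsubstituted ring-B enone (the ring-A enone is β,β-disubstituted) and, for stereoelectronic reasons, by axial attack leading to a chair enolate, on the face of the axial H4a and opposite to the axial C8a ester, which sets C6 as S.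

**Step 7**
Reactants: 13 methyl (4aR,6S,8aS)-4-methyl-2,8-dioxo-6-(prop-1-en-2-yl)-1,2,4a,5,6,7,8,8a-octahydronaphthalene-8a-carboxylate
Product: 15 (2R,4aR,6S,8S,8aR)-8a-(hydroxymethyl)-4-methyl-6-(prop-1-en-2-yl)-1,2,4a,5,6,7,8,8a-octahydronaphthalene-2,8-diol, via hydroxy ester 14 (not isolated)
Conditions: LiBH(s-Bu)3 (L-Selectride, 1.2 equiv), THF, −78 °C; then LiAlH4 (3 equiv), −78 to 0 °C
Reagents that add atoms: none
Why: The bulky borohydride attacks the C8 ketone along the equatorial trajectory because the axial face is blocked by the syn-axial isopropenyl group and H4a, giving the axial 8S alcohol cis to isopropenyl, and LiAlH4 then reduces the ester to the primary alcohol and the enone by 1,2-addition (hydride reductions; the allylic C2 carbinol is erased in step 8).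

**Step 8**
Reactants: 15 (2R,4aR,6S,8S,8aR)-8a-(hydroxymethyl)-4-methyl-6-(prop-1-en-2-yl)-1,2,4a,5,6,7,8,8a-octahydronaphthalene-2,8-diol
Product: 16 (4aR,6S,8S,8aR)-8-hydroxy-8a-(hydroxymethyl)-4-methyl-6-(prop-1-en-2-yl)-4a,5,6,7,8,8a-hexahydronaphthalen-2(1H)-one
Conditions: MnO2 (20 equiv), CH2Cl2, rt
Reagents that add atoms: none
Why: MnO2 oxidises only the allylic alcohol (chemoselective allylic oxidation), returning the ring-A enone and leaving the primary and the saturated secondary alcohol untouched.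

**Step 9**
Reactants: 16 (4aR,6S,8S,8aR)-8-hydroxy-8a-(hydroxymethyl)-4-methyl-6-(prop-1-en-2-yl)-4a,5,6,7,8,8a-hexahydronaphthalen-2(1H)-one
Product: 17 (4aR,6S,8S,8aR)-8a-[(tert-butyldimethylsilyloxy)methyl]-8-hydroxy-4-methyl-6-(prop-1-en-2-yl)-4a,5,6,7,8,8a-hexahydronaphthalen-2(1H)-one
Conditions: t-BuMe2SiCl (1.1 equiv), imidazole, CH2Cl2, 0 °C
Reagents that add atoms: tert-butyldimethylsilyl chloride CC(C)(C)[Si](C)(C)Cl
Why: Silyl ether formation is selective for the primary hydroxyl over the hindered axial secondary one (steric differentiation in silylation) and masks the future free CH2OH.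

**Step 10**
Reactants: 17 (4aR,6S,8S,8aR)-8a-[(tert-butyldimethylsilyloxy)methyl]-8-hydroxy-4-methyl-6-(prop-1-en-2-yl)-4a,5,6,7,8,8a-hexahydronaphthalen-2(1H)-one
Product: 18 (1S,4aR,6S,8S,8aS)-8a-[(tert-butyldimethylsilyloxy)methyl]-1,8-dihydroxy-4-methyl-6-(prop-1-en-2-yl)-4a,5,6,7,8,8a-hexahydronaphthalen-2(1H)-one
Conditions: KN(SiMe3)2 (2.3 equiv), THF, −78 °C; then 3-phenyl-2-(phenylsulfonyl)oxaziridine (1.3 equiv), −78 °C
Reagents that add atoms: 3-phenyl-2-(phenylsulfonyl)oxaziridine O=S(=O)(N1OC1c1ccccc1)c1ccccc1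
Why: After the first equivalent of base forms the C8 alkoxide, kinetic deprotonation gives the cross-conjugated potassium dienolate at C1, which is hydroxylated by the Davis oxaziridine (enolate α'-hydroxylation) mainly anti to the axial CH2OSi group (1S), a centre that is erased in step 11.

**Step 11**
Reactants: 18 (1S,4aR,6S,8S,8aS)-8a-[(tert-butyldimethylsilyloxy)methyl]-1,8-dihydroxy-4-methyl-6-(prop-1-en-2-yl)-4a,5,6,7,8,8a-hexahydronaphthalen-2(1H)-one
Product: 19 (4aR,6S,8S,8aS)-8a-[(tert-butyldimethylsilyloxy)methyl]-8-hydroxy-4-methyl-6-(prop-1-en-2-yl)-4a,5,6,7,8,8a-hexahydronaphthalene-1,2-dione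
Conditions: Cu(OAc)2 (2.2 equiv), MeOH/AcOH (20:1), rt
Reagents that add atoms: none
Why: Cu(OAc)2 oxidises α-hydroxy ketones through their copper enediolates (classical ketol to 1,2-dione oxidation) and leaves the isolated C8 alcohol alone, while the mildly acidic conditions at room temperature avoid enolisation toward C4a and retro-aldol cleavage.

**Step 12**
Reactants: 19 (4aR,6S,8S,8aS)-8a-[(tert-butyldimethylsilyloxy)methyl]-8-hydroxy-4-methyl-6-(prop-1-en-2-yl)-4a,5,6,7,8,8a-hexahydronaphthalene-1,2-dione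
Product: 20 (1R,2S,4aR,6S,8S,8aS)-8a-[(tert-butyldimethylsilyloxy)methyl]-4-methyl-6-(prop-1-en-2-yl)-1,2,4a,5,6,7,8,8a-octahydronaphthalene-1,2,8-triol
Conditions: NaBH4, CeCl3·7H2O, MeOH, −78 °C
Reagents that add atoms: none
Why: Luche reduction delivers hydride to both carbonyl groups from the face opposite to the axial CH2OSi group on C8a, by axial attack at C1 (the small free C8 hydroxyl on that face does not block and can coordinate cerium) and by attack anti to the 1,3-diaxial CH2OSi group at C2 as in 2-oxo steroids, which gives the cis-diol with C1 R (equatorial OH) and C2 S (pseudoaxial OH).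

**Step 13**
Reactants: 20 (1R,2S,4aR,6S,8S,8aS)-8a-[(tert-butyldimethylsilyloxy)methyl]-4-methyl-6-(prop-1-en-2-yl)-1,2,4a,5,6,7,8,8a-octahydronaphthalene-1,2,8-triol
Product: 23 (1R,2S,4aR,6S,8S,8aR)-8a-[(tert-butyldimethylsilyloxy)methyl]-4-methyl-6-(prop-1-en-2-yl)-1,2,4a,5,6,7,8,8a-octahydronaphthalene-1,2,8-triol 2,8-diacetate, via orthoester 21 (not isolated), via orthoester acetate 22 (not isolated)
Conditions: MeC(OMe)3, (1S)-(+)-camphor-10-sulfonic acid (5 mol %), CH2Cl2, rt; then Et3N, Ac2O, 4-(dimethylamino)pyridine, rt; then AcOH/H2O (4:1), 0 °C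
Reagents that add atoms: trimethyl orthoacetate CC(OC)(OC)OC; acetic anhydride CC(=O)OC(C)=O; water O
Why: Acid-catalysed transorthoesterification engages only the cis-1,2-diol as a five-membered cyclic orthoester, which protects it while the C8 alcohol is acetylated (DMAP-catalysed acylation), and mild acid hydrolysis then opens the orthoester under stereoelectronic control to the ester on the pseudoaxial oxygen (C2 acetate) and the free equatorial C1 hydroxyl, with no stereocentre changed.

**Step 14**
Reactants: 23 (1R,2S,4aR,6S,8S,8aR)-8a-[(tert-butyldimethylsilyloxy)methyl]-4-methyl-6-(prop-1-en-2-yl)-1,2,4a,5,6,7,8,8a-octahydronaphthalene-1,2,8-triol 2,8-diacetate; 24 3-methylbutanoyl chloride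
Product: 25 (1R,2S,4aR,6S,8S,8aS)-2,8-diacetoxy-8a-[(tert-butyldimethylsilyloxy)methyl]-4-methyl-6-(prop-1-en-2-yl)-1,2,4a,5,6,7,8,8a-octahydronaphthalen-1-yl 3-methylbutanoate
Conditions: 24 (3 equiv), pyridine, 4-(dimethylamino)pyridine (10 mol %), CH2Cl2, 0 °C to rt
Reagents that add atoms: none
Why: Nucleophilic (DMAP) catalysis of acylation esterifies the remaining equatorial secondary alcohol with retention, the excess acid chloride at low temperature making acylation faster than base-induced acetyl migration from O2 to O1.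

**Step 15**
Reactants: 25 (1R,2S,4aR,6S,8S,8aS)-2,8-diacetoxy-8a-[(tert-butyldimethylsilyloxy)methyl]-4-methyl-6-(prop-1-en-2-yl)-1,2,4a,5,6,7,8,8a-octahydronaphthalen-1-yl 3-methylbutanoate
Product: 26 (1R,2S,4aR,6S,8S,8aS)-2,8-diacetoxy-8a-(hydroxymethyl)-4-methyl-6-(prop-1-en-2-yl)-1,2,4a,5,6,7,8,8a-octahydronaphthalen-1-yl 3-methylbutanoate (CNP0257109.1)
Conditions: HF·pyridine, THF/pyridine, 0 °C to rt
Reagents that add atoms: none
Why: Fluoride-mediated desilylation under buffered acidic conditions (Si–F bond formation) frees the primary alcohol without the 1,3-acyl migration from O1 or O8 that a basic fluoride source could trigger, giving the target.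

**Compound list**
1 | methyl 2-oxocyclohexane-1-carboxylate | COC(=O)C1CCCCC1=O | starting material
2 | methyl 2-oxo-1-(phenylselanyl)cyclohexane-1-carboxylate (racemic, not isolated) | COC(=O)C1(CCCCC1=O)[Se]c1ccccc1 | intermediate
3 | methyl 2-oxo-1-(phenylseleninyl)cyclohexane-1-carboxylate (not isolated) | COC(=O)C1(CCCCC1=O)[Se](=O)c1ccccc1 | intermediate
4 | methyl 6-oxocyclohex-1-ene-1-carboxylate | COC(=O)C1=CCCCC1=O | intermediate
5 | acetaldehyde | CC=O | starting material
6 | methyl (2S)-2-acetyl-6-oxocyclohexane-1-carboxylate (C1 labile, keto/enol) | COC(=O)C1C(=O)CCC[C@@H]1C(C)=O | intermediate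
7 | 1,3-dibromopropan-2-one | BrCC(=O)CBr | starting material
8 | methyl (1S,2S)-2-acetyl-1-(3-bromo-2-oxopropyl)-6-oxocyclohexane-1-carboxylate | C1CC(=O)[C@@](CC(=O)CBr)(C(=O)OC)[C@H](C1)C(C)=O | intermediate
9 | methyl (4aS,8aS)-4-hydroxy-4-methyl-2,8-dioxodecahydronaphthalene-8a-carboxylate (C4 epimers, not isolated) | C1CC(=O)[C@@]2(C(=O)OC)[C@H](C1)C(C)(O)CC(=O)C2 | intermediate
10 | methyl (4aR,8aS)-4-methyl-2,8-dioxo-1,2,4a,5,6,7,8,8a-octahydronaphthalene-8a-carboxylate | C1CC(=O)[C@@]2(C(=O)OC)[C@H](C1)C(C)=CC(=O)C2 | intermediate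
11 | methyl (4aR,8aS)-4-methyl-2,8-dioxo-1,2,4a,5,8,8a-hexahydronaphthalene-8a-carboxylate | C1=CC(=O)[C@@]2(C(=O)OC)[C@H](C1)C(C)=CC(=O)C2 | intermediate
12 | isopropenylmagnesium bromide (prop-1-en-2-ylmagnesium bromide) | CC(=C)[Mg]Br | starting material
13 | methyl (4aR,6S,8aS)-4-methyl-2,8-dioxo-6-(prop-1-en-2-yl)-1,2,4a,5,6,7,8,8a-octahydronaphthalene-8a-carboxylate | C=C(C)[C@@H]1CC(=O)[C@@]2(C(=O)OC)[C@H](C1)C(C)=CC(=O)C2 | intermediate
14 | methyl (4aR,6S,8S,8aS)-8-hydroxy-4-methyl-2-oxo-6-(prop-1-en-2-yl)-1,2,4a,5,6,7,8,8a-octahydronaphthalene-8a-carboxylate (as lithium alkoxide, not isolated) | C=C(C)[C@@H]1C[C@H](O)[C@@]2(C(=O)OC)[C@H](C1)C(C)=CC(=O)C2 | intermediate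
15 | (2R,4aR,6S,8S,8aR)-8a-(hydroxymethyl)-4-methyl-6-(prop-1-en-2-yl)-1,2,4a,5,6,7,8,8a-octahydronaphthalene-2,8-diol (expected major C2 epimer; either epimer gives 16) | C=C(C)[C@@H]1C[C@H](O)[C@@]2(CO)[C@H](C1)C(C)=C[C@H](O)C2 | intermediate
16 | (4aR,6S,8S,8aR)-8-hydroxy-8a-(hydroxymethyl)-4-methyl-6-(prop-1-en-2-yl)-4a,5,6,7,8,8a-hexahydronaphthalen-2(1H)-one | C=C(C)[C@@H]1C[C@H](O)[C@@]2(CO)[C@H](C1)C(C)=CC(=O)C2 | intermediate
17 | (4aR,6S,8S,8aR)-8a-[(tert-butyldimethylsilyloxy)methyl]-8-hydroxy-4-methyl-6-(prop-1-en-2-yl)-4a,5,6,7,8,8a-hexahydronaphthalen-2(1H)-one | C=C(C)[C@@H]1C[C@H](O)[C@@]2(CO[Si](C)(C)C(C)(C)C)[C@H](C1)C(C)=CC(=O)C2 | intermediate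
18 | (1S,4aR,6S,8S,8aS)-8a-[(tert-butyldimethylsilyloxy)methyl]-1,8-dihydroxy-4-methyl-6-(prop-1-en-2-yl)-4a,5,6,7,8,8a-hexahydronaphthalen-2(1H)-one (expected major C1 epimer; either epimer gives 19) | C=C(C)[C@@H]1C[C@H](O)[C@@]2(CO[Si](C)(C)C(C)(C)C)[C@H](C1)C(C)=CC(=O)[C@H]2O | intermediate
19 | (4aR,6S,8S,8aS)-8a-[(tert-butyldimethylsilyloxy)methyl]-8-hydroxy-4-methyl-6-(prop-1-en-2-yl)-4a,5,6,7,8,8a-hexahydronaphthalene-1,2-dione | C=C(C)[C@@H]1C[C@H](O)[C@@]2(CO[Si](C)(C)C(C)(C)C)[C@H](C1)C(C)=CC(=O)C2=O | intermediate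
20 | (1R,2S,4aR,6S,8S,8aS)-8a-[(tert-butyldimethylsilyloxy)methyl]-4-methyl-6-(prop-1-en-2-yl)-1,2,4a,5,6,7,8,8a-octahydronaphthalene-1,2,8-triol | C=C(C)[C@@H]1C[C@H](O)[C@@]2(CO[Si](C)(C)C(C)(C)C)[C@H](C1)C(C)=C[C@H](O)[C@@H]2O | intermediate
21 | 1,2-O-(1-methoxyethylidene) derivative of 20 (cyclic methyl orthoacetate, orthoester carbon epimeric, other centres as in 20, not isolated) | C=C(C)[C@@H]1C[C@H](O)[C@@]2(CO[Si](C)(C)C(C)(C)C)[C@H](C1)C(C)=C[C@H](O3)[C@@H]2OC3(C)OC | intermediate
22 | 8-O-acetate of orthoester 21 (not isolated) | C=C(C)[C@@H]1C[C@H](OC(C)=O)[C@@]2(CO[Si](C)(C)C(C)(C)C)[C@H](C1)C(C)=C[C@H](O3)[C@@H]2OC3(C)OC | intermediate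
23 | (1R,2S,4aR,6S,8S,8aR)-8a-[(tert-butyldimethylsilyloxy)methyl]-4-methyl-6-(prop-1-en-2-yl)-1,2,4a,5,6,7,8,8a-octahydronaphthalene-1,2,8-triol 2,8-diacetate | C=C(C)[C@@H]1C[C@H](OC(C)=O)[C@@]2(CO[Si](C)(C)C(C)(C)C)[C@H](C1)C(C)=C[C@H](OC(C)=O)[C@@H]2O | intermediate
24 | 3-methylbutanoyl chloride (isovaleryl chloride) | CC(C)CC(=O)Cl | starting material
25 | (1R,2S,4aR,6S,8S,8aS)-2,8-diacetoxy-8a-[(tert-butyldimethylsilyloxy)methyl]-4-methyl-6-(prop-1-en-2-yl)-1,2,4a,5,6,7,8,8a-octahydronaphthalen-1-yl 3-methylbutanoate | C=C(C)[C@@H]1C[C@H](OC(C)=O)[C@@]2(CO[Si](C)(C)C(C)(C)C)[C@H](C1)C(C)=C[C@H](OC(C)=O)[C@@H]2OC(=O)CC(C)C | intermediate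
26 | (1R,2S,4aR,6S,8S,8aS)-2,8-diacetoxy-8a-(hydroxymethyl)-4-methyl-6-(prop-1-en-2-yl)-1,2,4a,5,6,7,8,8a-octahydronaphthalen-1-yl 3-methylbutanoate | C=C(C)[C@@H]1C[C@H](OC(C)=O)[C@@]2(CO)[C@H](C1)C(C)=C[C@H](OC(C)=O)[C@@H]2OC(=O)CC(C)C | target

**Totals and risks**
Total step count: 15. Longest linear sequence: 15 steps (1 to 26).

Three steps most likely to fail:

Step 2 (the proposed new Stetter addition). Risks are self-condensation of acetaldehyde, addition of the carbene to 4, and insufficient enantioselectivity. The fallback uses known chemistry, sets out from 4 and comes back at 6, and replaces the acyl anion by a nitronate. A bifunctional amine–thiourea-catalysed Michael addition of nitroethane to 4 (1-[3,5-bis(trifluoromethyl)phenyl]-3-[(1R,2R)-2-(dimethylamino)cyclohexyl]thiourea or its mirror image, whichever gives the 2S series, 10 mol %, toluene, rt) gives methyl (2S)-2-(1-nitroethyl)-6-oxocyclohexane-1-carboxylate F1 as a mixture at the nitro-bearing carbon. A Nef reaction (NaOMe, MeOH; then buffered aqueous TiCl3/NH4OAc) then turns the secondary nitro group into the ketone, which is 6.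

Step 4 (ring-A closure). Risks are simple debromination instead of aldol addition, and retro-aldol loss of 9. The fallback sets out from 6 and comes back at 10, and uses a neutral enol ether under Lewis acid activation in place of a reductively formed metal enolate. Alkylation of 6 with 2-methoxyallyl bromide (K2CO3, acetone) gives methyl (1S,2S)-2-acetyl-1-(2-methoxyprop-2-en-1-yl)-6-oxocyclohexane-1-carboxylate F2. BF3·OEt2 in CH2Cl2 at −78 °C then brings about an intramolecular Mukaiyama-type aldol addition of the enol ether to the acetyl ketone; aqueous work-up liberates aldol 9, which is dehydrated as in step 4 to 10.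

Step 12 (configuration at C1 and C2). The risk is that the external hydride is steered to the wrong face of the C1 ketone by the C8 substituent. The fallback sets out from 19 and comes back at 20, and uses internal hydride delivery. Me4NBH(OAc)3 in MeCN/AcOH at −30 °C binds the C8 hydroxyl and transfers hydride to the C1 ketone on the face of that hydroxyl (Evans–Saksena anti-1,3-diol reduction), leaving the conjugated C2 ketone, to give (1R,4aR,6S,8S,8aS)-8a-[(tert-butyldimethylsilyloxy)methyl]-1,8-dihydroxy-4-methyl-6-(prop-1-en-2-yl)-4a,5,6,7,8,8a-hexahydronaphthalen-2(1H)-one F3. NaBH4/CeCl3·7H2O (MeOH, −78 °C) then reduces the enone carbonyl anti to the CH2OSi group to give 20.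

Further compounds
F1 | step 2 | methyl (2S)-2-(1-nitroethyl)-6-oxocyclohexane-1-carboxylate | COC(=O)C1C(=O)CCC[C@@H]1C(C)[N+](=O)[O-]
F2 | step 4 | methyl (1S,2S)-2-acetyl-1-(2-methoxyprop-2-en-1-yl)-6-oxocyclohexane-1-carboxylate | C1CC(=O)[C@@](CC(=C)OC)(C(=O)OC)[C@H](C1)C(C)=O
F3 | step 12 | (1R,4aR,6S,8S,8aS)-8a-[(tert-butyldimethylsilyloxy)methyl]-1,8-dihydroxy-4-methyl-6-(prop-1-en-2-yl)-4a,5,6,7,8,8a-hexahydronaphthalen-2(1H)-one | C=C(C)[C@@H]1C[C@H](O)[C@@]2(CO[Si](C)(C)C(C)(C)C)[C@H](C1)C(C)=CC(=O)[C@@H]2O
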